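**Plan**

Numbering: chroman O1, C2, C3, C4, C4a, C5 to C8, C8a; side chain C1' to C8' counted from C2.
Enabling feature: O1 bridges the tertiary carbinol carbon C2 and arene carbon C8a, and C8a is ortho to C4a, the carbon that holds C4. The pyran ring can therefore be stitched on from the arene side at two neighbouring carbons, and no bond at C2 is made or broken.
Retrosynthesis: the O7 silyl group is removed, then O1–C8a (aryl C–O coupling at C8a–Br) and C4–C4a (B-alkyl Suzuki coupling at C4a–I) are cut, then C7'=C8' (Still–Gennari) and C5'–C6' (enolate alkylation), which leads to (R)-linalool, 3-bromo-5-methylphenol and a trifluoroethyl phosphonopropanoate.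
Forward: the E-methyl of linalool is hydroxylated, brominated, extended by two carbons and olefinated, so the chain is complete before any ring exists. The bromophenol is iodinated para and silylated. The vinyl group is hydroborated, one palladium catalyst then forms C4–C4a and O1–C8a in one flask (the only ring made, the pyran), and desilylation ends the route.
Stereochemistry: C2 is C3 of (R)-linalool and keeps its arrangement (R in the chroman); the 6E alkene is that of linalool, kept by oxidising its E-methyl; the 2Z enoate is set by the Still–Gennari olefination.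

Key step: step 9

Assumption: commercial (R)-(−)-linalool is taken as enantiopure, since no later step can upgrade C2, and any B–O bond formed between the tertiary hydroxyl and excess 9-BBN-H in step 8 is taken to be cleaved by the wet phosphate of step 9, so the alkylborane is drawn as the free alcohol.

**Route**

Step 1
Reactants: 1 (R)-linalool, (3R)-3,7-dimethylocta-1,6-dien-3-ol
Product: 2 (2E,6R)-2,6-dimethylocta-2,7-diene-1,6-diol
Conditions: SeO2 (0.5 equiv), tBuOOH (2 equiv), CH2Cl2, rt; then NaBH4, MeOH, 0 °C
Reagents that add atoms: tert-butyl hydroperoxide, CC(C)(C)OO (net oxygen source); selenium dioxide, O=[Se]=O (oxygen carrier)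
Why: Allylic hydroxylation with SeO2 and tBuOOH (ene reaction, then [2,3]-sigmatropic shift) should attack the electron-rich trisubstituted alkene at its E-methyl group, while the vinyl group has no allylic hydrogen and stays intact; borohydride returns any over-oxidised enal to the E-allylic alcohol and the stereocentre is not touched.

Step 2
Reactants: 2 (2E,6R)-2,6-dimethylocta-2,7-diene-1,6-diol
Product: 4 (3R,6E)-8-bromo-3,7-dimethylocta-1,6-dien-3-ol, via allylic mesylate 3 (not isolated)
Conditions: MsCl, Et3N, THF, −40 °C; then LiBr, THF, 0 °C; used at once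
Reagents that add atoms: lithium bromide, [Li+].[Br-]
Why: Sulfonylation should pick the unhindered primary allylic hydroxyl over the tertiary one, and SN2 displacement of the mesylate by bromide under non-ionising conditions should give the allylic bromide without allylic transposition or loss of the E geometry.

Step 3
Reactants: 4 (3R,6E)-8-bromo-3,7-dimethylocta-1,6-dien-3-ol
Product: 5 tert-butyl (4E,8R)-8-hydroxy-4,8-dimethyldeca-4,9-dienoate
Conditions: tBuOAc, LiN(iPr)2 (2.5 equiv each), THF, −78 °C; then 4, DMPU, −78 to −40 °C
Reagents that add atoms: tert-butyl acetate, CC(=O)OC(C)(C)C (as its lithium enolate)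
Why: SN2 alkylation of a lithium ester enolate by the primary allylic bromide adds C6' and C7'; one equivalent of enolate is given up to the tertiary hydroxyl, whose hindered lithium alkoxide should not compete as a nucleophile at −78 °C, and the tert-butyl ester enolate does not self-condense.

Step 4
Reactants: 5 tert-butyl (4E,8R)-8-hydroxy-4,8-dimethyldeca-4,9-dienoate
Product: 6 (4E,8R)-8-hydroxy-4,8-dimethyldeca-4,9-dienal
Conditions: iBu2AlH (2.2 equiv), CH2Cl2, −78 °C; MeOH, then aq. potassium sodium tartrate
Reagents that add atoms: none
Why: Partial ester reduction with iBu2AlH at −78 °C should stop at the aluminium hemiacetal, which releases the aldehyde only on work-up (the first hydride equivalent is taken by the free hydroxyl), and neither alkene is affected.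

Step 5
Reactants: 6 (4E,8R)-8-hydroxy-4,8-dimethyldeca-4,9-dienal; 7 methyl 2-[bis(2,2,2-trifluoroethoxy)phosphoryl]propanoate
Product: 8 methyl (2Z,6E,10R)-10-hydroxy-2,6,10-trimethyldodeca-2,6,11-trienoate
Conditions: 7, KN(SiMe3)2, 18-crown-6, THF, −78 °C; then 6
Reagents that add atoms: none
Why: In the Still–Gennari olefination the crown-separated potassium salt of the electron-poor phosphonate adds to the aldehyde and eliminates fast and irreversibly from the syn adduct, which should give the 2Z trisubstituted enoate under kinetic control; the phosphonate anion is too weak a base to disturb the tertiary alcohol.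

Step 6
Reactants: 9 3-bromo-5-methylphenol
Product: 10 3-bromo-4-iodo-5-methylphenol
Conditions: N-iodosuccinimide (1.0 equiv), TsOH·H2O (10 mol %), MeCN, 0 °C to rt
Reagents that add atoms: N-iodosuccinimide, O=C1CCC(=O)N1I
Why: Electrophilic aromatic iodination with acid-activated N-iodosuccinimide should be directed by the hydroxyl to its para position, which the ortho methyl group also activates, in line with the para-halogenation of 3,5-disubstituted phenols.

Step 7
Reactants: 10 3-bromo-4-iodo-5-methylphenol
Product: 11 (3-bromo-4-iodo-5-methylphenoxy)tri(propan-2-yl)silane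
Conditions: iPr3SiCl, imidazole, DMF, rt
Reagents that add atoms: chlorotri(propan-2-yl)silane, CC(C)[Si](Cl)(C(C)C)C(C)C
Why: Imidazole-promoted silylation of the unhindered phenol should give an aryl triisopropylsilyl ether that is bulky enough to withstand the phosphate and carbonate bases of step 9 and can be removed with fluoride at the end.

Step 8
Reactants: 8 methyl (2Z,6E,10R)-10-hydroxy-2,6,10-trimethyldodeca-2,6,11-trienoate
Product: 12 methyl (2Z,6E,10S)-12-(9-borabicyclo[3.3.1]nonan-9-yl)-10-hydroxy-2,6,10-trimethyldodeca-2,6-dienoate
Conditions: 9-BBN-H dimer (1.5 equiv B–H), THF, 0 °C to rt; solvent removed under argon, crude 12 used at once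
Reagents that add atoms: 9-borabicyclo[3.3.1]nonane, B1C2CCCC1CCC2
Why: Anti-Markovnikov hydroboration with the bulky dialkylborane should be far faster at the monosubstituted vinyl group than at the trisubstituted alkene or the conjugated enoate and places boron on the terminal carbon (future C4); the carbinol centre is unchanged in space, and its descriptor becomes S only because the priorities change.

Step 9
Reactants: 12 methyl (2Z,6E,10S)-12-(9-borabicyclo[3.3.1]nonan-9-yl)-10-hydroxy-2,6,10-trimethyldodeca-2,6-dienoate (1.3 equiv); 11 (3-bromo-4-iodo-5-methylphenoxy)tri(propan-2-yl)silane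
Product: 14 methyl (2Z,6E)-9-[(2R)-2,5-dimethyl-7-{[tri(propan-2-yl)silyl]oxy}-3,4-dihydro-2H-chromen-2-yl]-2,6-dimethylnona-2,6-dienoate, via bromoaryl carbinol 13 (not isolated)
Conditions: Pd(OAc)2 (5 mol %), 2-(di-tert-butylphosphino)-1,1'-binaphthyl (10 mol %), K3PO4·H2O (3 equiv), THF, 45 °C; then Cs2CO3 (3 equiv), toluene, 85 °C
Reagents that add atoms: none
Why: Zerovalent palladium, formed from Pd(OAc)2 and the phosphine, should add oxidatively to the C4a–I bond of 11, accept C4 from the phosphate-activated borane 12 and reductively eliminate to give C4–C4a in bromide 13 (B-alkyl Suzuki–Miyaura coupling). On warming with Cs2CO3 the same catalyst should add to the C8a–Br bond, bind the tertiary alkoxide and form O1–C8a by C–O reductive elimination (intramolecular Buchwald–Hartwig-type aryl etherification). The one ring closed is the pyran, by intramolecular O-arylation through a seven-membered aryl(alkoxo)palladium chelate that contracts to the six-membered ring. No stereocentre is created, since C2 takes no part in either bond formation and the (R) arrangement bought with linalool reaches the chroman unchanged; because the carbinol carbon bears no hydrogen, the alkoxopalladium intermediate cannot collapse by β-hydride elimination to a ketone and a reduced arene. The step needs site selectivity (iodide before bromide), which rests on the much faster oxidative addition of C–I, and chemoselectivity, which rests on mild phosphate and carbonate bases that spare the methyl enoate and the aryl silyl ether; the halogen pattern places C4a between the C5 methyl and C8a.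

Step 10
Reactants: 14 methyl (2Z,6E)-9-[(2R)-2,5-dimethyl-7-{[tri(propan-2-yl)silyl]oxy}-3,4-dihydro-2H-chromen-2-yl]-2,6-dimethylnona-2,6-dienoate
Product: 15 methyl (2Z,6E)-9-[(2R)-7-hydroxy-2,5-dimethyl-3,4-dihydro-2H-chromen-2-yl]-2,6-dimethylnona-2,6-dienoate (CNP0319148.1)
Conditions: Bu4NF, AcOH (1:1), THF, 0 °C
Reagents that add atoms: none
Why: Fluoride-induced cleavage of the aryl silyl ether, buffered with acetic acid so that the phenoxide is protonated at once and the methyl enoate is neither saponified nor isomerised, should release the target.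

**Compound list**

1 | (R)-linalool, (3R)-3,7-dimethylocta-1,6-dien-3-ol | CC(C)=CCC[C@@](C)(O)C=C | starting material
2 | (2E,6R)-2,6-dimethylocta-2,7-diene-1,6-diol | OC/C(C)=C/CC[C@@](C)(O)C=C | intermediate
3 | (2E,6R)-6-hydroxy-2,6-dimethylocta-2,7-dien-1-yl methanesulfonate | CS(=O)(=O)OC/C(C)=C/CC[C@@](C)(O)C=C | intermediate (not isolated)
4 | (3R,6E)-8-bromo-3,7-dimethylocta-1,6-dien-3-ol | BrC/C(C)=C/CC[C@@](C)(O)C=C | intermediate
5 | tert-butyl (4E,8R)-8-hydroxy-4,8-dimethyldeca-4,9-dienoate | CC(C)(C)OC(=O)CC/C(C)=C/CC[C@@](C)(O)C=C | intermediate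
6 | (4E,8R)-8-hydroxy-4,8-dimethyldeca-4,9-dienal | O=CCC/C(C)=C/CC[C@@](C)(O)C=C | intermediate
7 | methyl 2-[bis(2,2,2-trifluoroethoxy)phosphoryl]propanoate | COC(=O)C(C)P(=O)(OCC(F)(F)F)OCC(F)(F)F | starting material
8 | methyl (2Z,6E,10R)-10-hydroxy-2,6,10-trimethyldodeca-2,6,11-trienoate | COC(=O)/C(C)=C\CC/C(C)=C/CC[C@@](C)(O)C=C | intermediate
9 | 3-bromo-5-methylphenol | Cc1cc(O)cc(Br)c1 | starting material
10 | 3-bromo-4-iodo-5-methylphenol | Cc1cc(O)cc(Br)c1I | intermediate
11 | (3-bromo-4-iodo-5-methylphenoxy)tri(propan-2-yl)silane (1-bromo-2-iodo-3-methyl-5-{[tri(propan-2-yl)silyl]oxy}benzene) | Cc1cc(O[Si](C(C)C)(C(C)C)C(C)C)cc(Br)c1I | intermediate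
12 | methyl (2Z,6E,10S)-12-(9-borabicyclo[3.3.1]nonan-9-yl)-10-hydroxy-2,6,10-trimethyldodeca-2,6-dienoate | COC(=O)/C(C)=C\CC/C(C)=C/CC[C@@](C)(O)CCB1C2CCCC1CCC2 | intermediate
13 | methyl (2Z,6E,10R)-12-(2-bromo-6-methyl-4-{[tri(propan-2-yl)silyl]oxy}phenyl)-10-hydroxy-2,6,10-trimethyldodeca-2,6-dienoate | COC(=O)/C(C)=C\CC/C(C)=C/CC[C@@](C)(O)CCc1c(C)cc(O[Si](C(C)C)(C(C)C)C(C)C)cc1Br | intermediate (not isolated)
14 | methyl (2Z,6E)-9-[(2R)-2,5-dimethyl-7-{[tri(propan-2-yl)silyl]oxy}-3,4-dihydro-2H-chromen-2-yl]-2,6-dimethylnona-2,6-dienoate | COC(=O)/C(C)=C\CC/C(C)=C/CC[C@]1(C)CCc2c(C)cc(O[Si](C(C)C)(C(C)C)C(C)C)cc2O1 | intermediate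
15 | methyl (2Z,6E)-9-[(2R)-7-hydroxy-2,5-dimethyl-3,4-dihydro-2H-chromen-2-yl]-2,6-dimethylnona-2,6-dienoate | COC(=O)/C(C)=C\CC/C(C)=C/CC[C@]1(C)CCc2c(C)cc(O)cc2O1 | target

**Count and risks**

Total step count: 10. Longest linear sequence: 8 steps (steps 1 to 5, 8, 9 and 10, from (R)-linalool); steps 6 and 7 form the arene branch.

Steps most likely to fail:

1. Step 9. The sequence may stall after the first coupling if C–O reductive elimination from the hindered tertiary alkoxide is slow, which would lead to loss of bromine by reduction. Oxidative addition at C–Br may also begin before the iodide is consumed, and the wet base may start to hydrolyse the ester or the silyl ether. The fallback sets out from 11 and 12 and returns at 14, with the two bonds made in separate flasks by different metals. A classical B-alkyl Suzuki–Miyaura coupling (PdCl2(dppf), dppf = 1,1'-bis(diphenylphosphino)ferrocene, K3PO4, DMF–THF, 50 °C), whose ligand does not promote C–O coupling, should stop at bromoaryl carbinol 13, which would be isolated. The pyran would then be closed by an Ullmann-type intramolecular O-arylation with monovalent copper (CuI, 1,10-phenanthroline, Cs2CO3, toluene, 110 °C). This fallback makes no compound outside the list (F0).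

2. Step 3. The lithium alkoxide formed from the tertiary hydroxyl may displace the allylic bromide intramolecularly (SN2' closure to a vinyl tetrahydrofuran) in competition with C-alkylation. The fallback sets out from 4 and returns at 5. The hydroxyl would be masked first (Et3SiOTf, 2,6-lutidine, CH2Cl2, −78 °C) to give {[(3R,6E)-8-bromo-3,7-dimethylocta-1,6-dien-3-yl]oxy}(triethyl)silane F1. Alkylation with only a slight excess of the tert-butyl acetate enolate would give tert-butyl (4E,8R)-4,8-dimethyl-8-[(triethylsilyl)oxy]deca-4,9-dienoate F2, and Bu4NF with AcOH in THF would remove the silyl ether to give 5.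

3. Step 6. Iodine may enter ortho to the hydroxyl instead of at the para position flanked by bromine and methyl, or a second iodination may follow. The fallback sets out from 9 and returns at 11 by reversing the order. Silylation (iPr3SiCl, imidazole, DMF) would give (3-bromo-5-methylphenoxy)tri(propan-2-yl)silane F3, whose bulky silyloxy group screens both ortho positions. Iodination (I2, AgOSO2CF3, CH2Cl2, 0 °C) should then occur para and give 11 directly.

**Further compounds**

F0 | step 9 | none | none
F1 | step 3 | {[(3R,6E)-8-bromo-3,7-dimethylocta-1,6-dien-3-yl]oxy}(triethyl)silane | BrC/C(C)=C/CC[C@@](C)(O[Si](CC)(CC)CC)C=C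
F2 | step 3 | tert-butyl (4E,8R)-4,8-dimethyl-8-[(triethylsilyl)oxy]deca-4,9-dienoate | CC(C)(C)OC(=O)CC/C(C)=C/CC[C@@](C)(O[Si](CC)(CC)CC)C=C
F3 | step 6 | (3-bromo-5-methylphenoxy)tri(propan-2-yl)silane | Cc1cc(O[Si](C(C)C)(C(C)C)C(C)C)cc(Br)c1
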